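**Strategy.** The route rests on cutting the bond between dioxane C6 and the side-chain CH2 as an sp2–sp3 bond. C6, the fully substituted ring carbon on O1, is a masked ketone, so it is carried as the internal carbon of a 2-bromo-1-alkene. A Negishi coupling joins this vinyl bromide, which already holds the C4 methyl stereocentre, to the complete enantiopure side chain. Ozonolysis in methanol then turns the coupled carbon into a hydroperoxy ketal whose OOH opens a β-lactone with inversion, closing the 1,2-dioxane and releasing the C3 acetic acid arm. Axial methyl delivery to the C6 peroxycarbenium ion sets the last stereocentre.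

Key step: step 4

Assumption: in step 7 O-TMS-quinine is taken to be the pseudoenantiomer that gives the 4R lactone; should the sense be the opposite, O-TMS-quinidine replaces it and nothing else changes.

Step 1
Reactants: 1 (4R)-4-benzyl-3-propanoyl-1,3-oxazolidin-2-one; 2 2,3-dibromoprop-1-ene
Product: 4 (4R)-4-benzyl-3-[(2S)-4-bromo-2-methylpent-4-enoyl]-1,3-oxazolidin-2-one, via sodium Z-enolate 3 (not isolated)
Conditions: NaHMDS, THF, −78 °C; then 2, −78 to −40 °C
Reagents that add atoms: none
Why: Auxiliary-controlled (Evans) alkylation: the chelated sodium Z-enolate 3 should be alkylated at the allylic bromide on the face opposite the benzyl group, which sets the future C4 centre as 2S, while the vinylic bromide stays untouched.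

Step 2
Reactants: 5 (8-bromooctyl)benzene; 6 (2S)-3-bromo-2-methylpropan-1-ol
Product: 8 (2R)-2-methyl-11-phenylundecan-1-ol, via 8-phenyloctylmagnesium bromide 7 (not isolated)
Conditions: Mg, THF, rt (5 to 7, 2.3 equiv); then 6, Li2CuCl4 (3 mol %), THF, −78 °C to rt; 1 M HCl work-up
Reagents that add atoms: none
Why: Copper-catalysed sp3–sp3 Grignard cross-coupling at the primary bromide (one further equivalent of 7 only deprotonates the hydroxyl group); the stereocentre of 6 is not involved and its descriptor changes from S to R only through the CIP priorities.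

Step 3
Reactants: 8 (2R)-2-methyl-11-phenylundecan-1-ol
Product: 9 (2R)-1-iodo-2-methyl-11-phenylundecane
Conditions: I2, PPh3, imidazole, CH2Cl2, 0 °C to rt
Reagents that add atoms: iodine, II
Why: Appel-type iodination of the primary alcohol through the alkoxyphosphonium iodide; the neighbouring stereocentre is not touched.

Step 4
Reactants: 9 (2R)-1-iodo-2-methyl-11-phenylundecane; 4 (4R)-4-benzyl-3-[(2S)-4-bromo-2-methylpent-4-enoyl]-1,3-oxazolidin-2-one
Product: 11 (4R)-4-benzyl-3-[(2S,6R)-2,6-dimethyl-4-methylidene-15-phenylpentadecanoyl]-1,3-oxazolidin-2-one, via alkylzinc iodide 10 (not isolated)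
Conditions: Zn dust, LiCl, THF, 40 °C (9 to 10); then 4, Pd(OAc)2 (2 mol %), SPhos (4 mol %), THF, rt
Reagents that add atoms: none
Why: Zinc inserts into the C–I bond of 9 to give the primary alkylzinc iodide 10; Pd(0) then adds oxidatively to the vinylic C–Br bond of 4, and transmetalation followed by reductive elimination forms the C(sp2)–C(sp3) bond between the future C6 and the side-chain CH2 (Negishi alkyl–alkenyl cross-coupling, a known reaction type used unchanged). No ring is closed and no stereocentre is formed, so none can be lost: the methyl-bearing carbon of 10 is β to zinc and configurationally inert, and the imide α-carbon is not enolised under these neutral conditions. The step needs chemoselectivity for the C–Br bond over the two imide carbonyl groups, secured by the low nucleophilicity of RZnI, and reductive elimination faster than β-hydride elimination, secured by the bulky biarylphosphine. Its value lies in what the coupled sp2 carbon becomes: ozonolysis in methanol (step 8) converts exactly this carbon into the peroxyketal carbon C6.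

Step 5
Reactants: 11 (4R)-4-benzyl-3-[(2S,6R)-2,6-dimethyl-4-methylidene-15-phenylpentadecanoyl]-1,3-oxazolidin-2-one
Product: 12 (2S,6R)-2,6-dimethyl-4-methylidene-15-phenylpentadecan-1-ol
Conditions: LiBH4, THF, 0 °C; aqueous work-up
Reagents that add atoms: none
Why: Reductive cleavage of the N-acyl oxazolidinone by LiBH4 should release the primary alcohol and the auxiliary without affecting the 1,1-disubstituted alkene or either stereocentre.

Step 6
Reactants: 12 (2S,6R)-2,6-dimethyl-4-methylidene-15-phenylpentadecan-1-ol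
Product: 13 (2S,6R)-2,6-dimethyl-4-methylidene-15-phenylpentadecanal
Conditions: Dess–Martin periodinane, CH2Cl2, 0 °C to rt
Reagents that add atoms: none
Why: Dess–Martin oxidation under non-basic conditions should give the α-branched aldehyde without epimerisation; it is used at once.

Step 7
Reactants: 13 (2S,6R)-2,6-dimethyl-4-methylidene-15-phenylpentadecanal
Product: 14 (4R)-4-[(2S,6R)-6-methyl-4-methylidene-15-phenylpentadecan-2-yl]oxetan-2-one
Conditions: AcCl, iPr2NEt, O-TMS-quinine (10 mol %), LiClO4, CH2Cl2/Et2O, −78 °C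
Reagents that add atoms: acetyl chloride, CC(=O)Cl
Why: Alkaloid/LiClO4-catalysed ketene–aldehyde [2+2] cycloaddition: the ammonium enolate formed from ketene and the alkaloid adds to the lithium-activated aldehyde and closes the β-lactone, the alkaloid controlling the new centre as 4R (anti to the methyl group).

Step 8
Reactants: 14 (4R)-4-[(2S,6R)-6-methyl-4-methylidene-15-phenylpentadecan-2-yl]oxetan-2-one
Product: 15 (4R)-4-[(2S,6R)-4-hydroperoxy-4-methoxy-6-methyl-15-phenylpentadecan-2-yl]oxetan-2-one (both epimers at the ketal carbon)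
Conditions: O3, CH2Cl2/MeOH 4:1, −78 °C; N2 purge; cold concentration
Reagents that add atoms: ozone, [O-][O+]=O; methanol, CO
Why: Criegee ozonolysis of the 1,1-disubstituted alkene: cycloreversion of the primary ozonide places the carbonyl oxide on the disubstituted carbon and methanol traps it as the α-methoxy hydroperoxide, while arene and β-lactone are inert at −78 °C; the new ketal carbon forms as both epimers, which is harmless because it is ionised in step 10.

Step 9
Reactants: 15 (4R)-4-[(2S,6R)-4-hydroperoxy-4-methoxy-6-methyl-15-phenylpentadecan-2-yl]oxetan-2-one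
Product: 17 2-[(3S,4S)-6-methoxy-4-methyl-6-[(2R)-2-methyl-11-phenylundecyl]-1,2-dioxan-3-yl]acetic acid (both C6 epimers), via caesium carboxylate 16 (not isolated)
Conditions: Cs2CO3, DMF (0.02 M), 0 °C to rt; then AcOH
Reagents that add atoms: none
Why: Proposed new method: the caesium peroxide anion of 15 should attack the lactone C4 in a 6-exo-tet SN2 reaction (alkyl–oxygen cleavage driven by ring strain, carboxylate as leaving group), which closes the 1,2-dioxane, inverts that carbon to 3S (cis to the C4 methyl group) and releases the acetic acid arm; the closest known reaction types are the intramolecular alkylation of hydroperoxides by sulfonates, epoxides and oxetanes and the C4–O opening of β-lactones by soft nucleophiles.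

Step 10
Reactants: 17 2-[(3S,4S)-6-methoxy-4-methyl-6-[(2R)-2-methyl-11-phenylundecyl]-1,2-dioxan-3-yl]acetic acid
Product: 20 2-[(3S,4S,6R)-4,6-dimethyl-6-[(2R)-2-methyl-11-phenylundecyl]-1,2-dioxan-3-yl]acetic acid, via trimethylsilyl ester 18 (not isolated), via methylated trimethylsilyl ester 19 (not isolated)
Conditions: BSA, CH2Cl2, rt; then Me3Al (5 equiv), TMSOTf (1.2 equiv), −78 °C; aqueous HCl/Rochelle salt work-up
Reagents that add atoms: trimethylaluminium, C[Al](C)C
Why: Proposed new method: after transient silylation of the acid, TMSOTf should ionise the peroxyketal to the C6 peroxycarbenium ion and Me3Al, which has no β-hydrogen, should transfer methyl along the axial trajectory of the half-chair that keeps the C4 methyl group pseudo-equatorial, that is on the face opposite to the C4 methyl group and the C3 arm, which sets C6 as R; the closest known reaction types are the Sakurai-type allylation of cyclic peroxyketals through peroxycarbenium ions and the C-methylation of cyclic ketals and glycosyl donors with Me3Al.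

**Compound list**

1 | (4R)-4-benzyl-3-propanoyl-1,3-oxazolidin-2-one | CCC(=O)N1[C@H](Cc2ccccc2)COC1=O | starting material
2 | 2,3-dibromoprop-1-ene | C=C(Br)CBr | starting material
3 | sodium Z-enolate of 1 | C/C=C(\[O-])N1[C@H](Cc2ccccc2)COC1=O.[Na+] | intermediate
4 | (4R)-4-benzyl-3-[(2S)-4-bromo-2-methylpent-4-enoyl]-1,3-oxazolidin-2-one | C=C(Br)C[C@H](C)C(=O)N1[C@H](Cc2ccccc2)COC1=O | intermediate
5 | (8-bromooctyl)benzene | BrCCCCCCCCc1ccccc1 | starting material
6 | (2S)-3-bromo-2-methylpropan-1-ol | OC[C@H](C)CBr | starting material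
7 | 8-phenyloctylmagnesium bromide | Br[Mg]CCCCCCCCc1ccccc1 | intermediate
8 | (2R)-2-methyl-11-phenylundecan-1-ol | OC[C@H](C)CCCCCCCCCc1ccccc1 | intermediate
9 | (2R)-1-iodo-2-methyl-11-phenylundecane | IC[C@H](C)CCCCCCCCCc1ccccc1 | intermediate
10 | [(2R)-2-methyl-11-phenylundecyl]zinc iodide | I[Zn]C[C@H](C)CCCCCCCCCc1ccccc1 | intermediate
11 | (4R)-4-benzyl-3-[(2S,6R)-2,6-dimethyl-4-methylidene-15-phenylpentadecanoyl]-1,3-oxazolidin-2-one | C=C(C[C@H](C)CCCCCCCCCc1ccccc1)C[C@H](C)C(=O)N1[C@H](Cc2ccccc2)COC1=O | intermediate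
12 | (2S,6R)-2,6-dimethyl-4-methylidene-15-phenylpentadecan-1-ol | C=C(C[C@H](C)CCCCCCCCCc1ccccc1)C[C@H](C)CO | intermediate
13 | (2S,6R)-2,6-dimethyl-4-methylidene-15-phenylpentadecanal | C=C(C[C@H](C)CCCCCCCCCc1ccccc1)C[C@H](C)C=O | intermediate
14 | (4R)-4-[(2S,6R)-6-methyl-4-methylidene-15-phenylpentadecan-2-yl]oxetan-2-one | C=C(C[C@H](C)CCCCCCCCCc1ccccc1)C[C@H](C)[C@@H](CC2=O)O2 | intermediate
15 | (4R)-4-[(2S,6R)-4-hydroperoxy-4-methoxy-6-methyl-15-phenylpentadecan-2-yl]oxetan-2-one (both epimers at the ketal carbon) | COC(OO)(C[C@H](C)CCCCCCCCCc1ccccc1)C[C@H](C)[C@@H](CC2=O)O2 | intermediate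
16 | caesium 2-[(3S,4S)-6-methoxy-4-methyl-6-[(2R)-2-methyl-11-phenylundecyl]-1,2-dioxan-3-yl]acetate (both C6 epimers) | C[C@H](CCCCCCCCCc1ccccc1)CC1(OC)C[C@H](C)[C@H](CC(=O)[O-])OO1.[Cs+] | intermediate
17 | 2-[(3S,4S)-6-methoxy-4-methyl-6-[(2R)-2-methyl-11-phenylundecyl]-1,2-dioxan-3-yl]acetic acid (both C6 epimers) | C[C@H](CCCCCCCCCc1ccccc1)CC1(OC)C[C@H](C)[C@H](CC(=O)O)OO1 | intermediate
18 | trimethylsilyl 2-[(3S,4S)-6-methoxy-4-methyl-6-[(2R)-2-methyl-11-phenylundecyl]-1,2-dioxan-3-yl]acetate (both C6 epimers) | C[C@H](CCCCCCCCCc1ccccc1)CC1(OC)C[C@H](C)[C@H](CC(=O)O[Si](C)(C)C)OO1 | intermediate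
19 | trimethylsilyl 2-[(3S,4S,6R)-4,6-dimethyl-6-[(2R)-2-methyl-11-phenylundecyl]-1,2-dioxan-3-yl]acetate | C[C@H](CCCCCCCCCc1ccccc1)C[C@]1(C)C[C@H](C)[C@H](CC(=O)O[Si](C)(C)C)OO1 | intermediate
20 | 2-[(3S,4S,6R)-4,6-dimethyl-6-[(2R)-2-methyl-11-phenylundecyl]-1,2-dioxan-3-yl]acetic acid | C[C@H](CCCCCCCCCc1ccccc1)C[C@]1(C)C[C@H](C)[C@H](CC(=O)O)OO1 | target

**Step count.** Total: 10 steps. Longest linear sequence: 9 steps (5/6 → 8 → 9 → 11 → 12 → 13 → 14 → 15 → 17 → 20).

**Steps most likely to fail**

1. Step 10 (Proposed new method). The organoaluminium reagent may attack the O–O bond, or the peroxycarbenium ion may lose a proton or fragment faster than it is methylated; facial control could also erode. Fallback with known chemistry, setting out from β-lactone 14: a cobalt-catalysed Mukaiyama–Isayama silylperoxidation (Co(thd)2, O2, Et3SiH, 1,2-dichloroethane, rt) adds H to the terminal CH2 and the peroxide to the disubstituted carbon, giving the tertiary triethylsilyl peroxide F1 that already carries the C6 methyl group, as both epimers. Fluoride (TBAF, THF, 0 °C) then frees the peroxide anion, which closes the ring onto the β-lactone under the conditions of step 9. The target and its C6 epimer F2 are separated by preparative HPLC, and the route is rejoined at 20. This trades facial control at C6 for a separation.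

2. Step 9 (Proposed new method). SN2 attack at the hindered lactone carbon may be slower than β-elimination to the unsaturated acid or attack at the acyl carbon. Fallback with known chemistry (intramolecular displacement of a sulfonate by a hydroperoxy ketal), setting out from 14: LiBH4 reduces the lactone to the diol F3 with the carbinol configuration retained; TBSCl/imidazole protects the primary hydroxyl to give the silyl ether F4; MsCl/Et3N gives the secondary mesylate F5; ozonolysis in CH2Cl2/MeOH gives the hydroperoxy ketal mesylate F6; KOtBu/18-crown-6 in THF closes the ring with inversion to the 1,2-dioxane silyl ether F7; HF·pyridine gives the alcohol F8; TEMPO/PhI(OAc)2 in MeCN/H2O oxidises it to the acid, and the route is rejoined at 17.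

3. Step 7. The alkaloid has to override the Felkin preference of the α-methyl aldehyde (mismatched double diastereoselection), and the aldehyde may epimerise under the amine base; either process would give a mixed lactone. Fallback, setting out from 13: a Felkin–Anh-controlled Mukaiyama aldol addition of 1-(tert-butyldimethylsilyloxy)-1-methoxyethene (BF3·OEt2, CH2Cl2, −78 °C) should give the syn β-hydroxy ester F9; LiOH gives the β-hydroxy acid F10; Mitsunobu lactonisation (PPh3, DIAD, THF, hydroxyl activation) closes the β-lactone with inversion at the carbinol carbon, and the route is rejoined at 14.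

Further compounds
F1 | step 10 | (4R)-4-[(2S,6R)-4,6-dimethyl-15-phenyl-4-(triethylsilylperoxy)pentadecan-2-yl]oxetan-2-one (both epimers at the peroxide carbon) | CC[Si](CC)(CC)OOC(C)(C[C@H](C)CCCCCCCCCc1ccccc1)C[C@H](C)[C@@H](CC2=O)O2
F2 | step 10 | 2-[(3S,4S,6S)-4,6-dimethyl-6-[(2R)-2-methyl-11-phenylundecyl]-1,2-dioxan-3-yl]acetic acid | C[C@H](CCCCCCCCCc1ccccc1)C[C@@]1(C)C[C@H](C)[C@H](CC(=O)O)OO1
F3 | step 9 | (3R,4S,8R)-4,8-dimethyl-6-methylidene-17-phenylheptadecane-1,3-diol | C=C(C[C@H](C)CCCCCCCCCc1ccccc1)C[C@H](C)[C@@H](CCO)O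
F4 | step 9 | (3R,4S,8R)-1-[(tert-butyldimethylsilyl)oxy]-4,8-dimethyl-6-methylidene-17-phenylheptadecan-3-ol | C=C(C[C@H](C)CCCCCCCCCc1ccccc1)C[C@H](C)[C@@H](CCO[Si](C)(C)C(C)(C)C)O
F5 | step 9 | (3R,4S,8R)-1-[(tert-butyldimethylsilyl)oxy]-4,8-dimethyl-6-methylidene-17-phenylheptadecan-3-yl methanesulfonate | C=C(C[C@H](C)CCCCCCCCCc1ccccc1)C[C@H](C)[C@@H](CCO[Si](C)(C)C(C)(C)C)OS(C)(=O)=O
F6 | step 9 | (3R,4S,8R)-1-[(tert-butyldimethylsilyl)oxy]-6-hydroperoxy-6-methoxy-4,8-dimethyl-17-phenylheptadecan-3-yl methanesulfonate (both C6 epimers) | COC(OO)(C[C@H](C)CCCCCCCCCc1ccccc1)C[C@H](C)[C@@H](CCO[Si](C)(C)C(C)(C)C)OS(C)(=O)=O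
F7 | step 9 | tert-butyl{2-[(3S,4S)-6-methoxy-4-methyl-6-[(2R)-2-methyl-11-phenylundecyl]-1,2-dioxan-3-yl]ethoxy}dimethylsilane (both C6 epimers) | C[C@H](CCCCCCCCCc1ccccc1)CC1(OC)C[C@H](C)[C@H](CCO[Si](C)(C)C(C)(C)C)OO1
F8 | step 9 | 2-[(3S,4S)-6-methoxy-4-methyl-6-[(2R)-2-methyl-11-phenylundecyl]-1,2-dioxan-3-yl]ethan-1-ol (both C6 epimers) | C[C@H](CCCCCCCCCc1ccccc1)CC1(OC)C[C@H](C)[C@H](CCO)OO1
F9 | step 7 | methyl (3S,4S,8R)-3-hydroxy-4,8-dimethyl-6-methylidene-17-phenylheptadecanoate | C=C(C[C@H](C)CCCCCCCCCc1ccccc1)C[C@H](C)[C@H](CC(=O)OC)O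
F10 | step 7 | (3S,4S,8R)-3-hydroxy-4,8-dimethyl-6-methylidene-17-phenylheptadecanoic acid | C=C(C[C@H](C)CCCCCCCCCc1ccccc1)C[C@H](C)[C@H](CC(=O)O)O
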